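## Retrosynthetic overview

1. Germacranolide numbering is used (C1 carbinol, C3 acetate, C4(C15)=C5, C6 lactone oxygen, C7, C8 angelate, C9=C10(C14), C11=C13, C12 carbonyl). The last C–C bond is C1–C10: a chromium-electrocatalysed Nozaki–Hiyama–Kishi ring closure of the ten-membered carbocycle, followed by Luche reduction of the C15 enal.
2. C4–C5: Nozaki–Hiyama–Kishi union of a lactone C5 aldehyde with a 5-iodo-dihydropyran made from 2-deoxy-D-ribose (C1–C4, C15 and the C3 stereocentre). Acid then opens the pyran to the C15 enal, which fixes the 4,5 geometry, and to the C1 aldehyde.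
3. C7–C8: decatungstate-photocatalysed addition of the acyl radical of but-2-ynal to silylated (S)-5-(hydroxymethyl)butenolide (C6 bought, C7 trans to it). Felkin reduction (C8), syn hydrosilylation (E C9=C10, masked iodide), angeloylation and Eschenmoser methylenation follow.
4. Ring order: the γ-lactone is bought as the butenolide; the sugar pyran is a temporary ring opened in step 14; the ten-membered ring is formed last, in step 16.

Assumption: (S)-5-(hydroxymethyl)furan-2(5H)-one, but-2-ynal, 2-deoxy-D-ribose and angelic acid are bought; TBS = tert-butyldimethylsilyl.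

## Route

Step 1
Reactants: 1 (S)-5-(hydroxymethyl)furan-2(5H)-one
Product: 2 (S)-5-[(tert-butyldimethylsilyloxy)methyl]furan-2(5H)-one
Conditions: TBSCl, imidazole, CH2Cl2, 0 °C to rt
Reagents that add atoms: tert-butyldimethylsilyl chloride, CC(C)(C)[Si](C)(C)Cl
Why: Standard silylation of the primary alcohol; the bought C6 stereocentre is not touched and the bulky CH2OTBS group later shields one face of the butenolide.

Step 2
Reactants: 2 (S)-5-[(tert-butyldimethylsilyloxy)methyl]furan-2(5H)-one; 3 but-2-ynal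
Product: 4 (4S,5S)-4-(but-2-ynoyl)-5-[(tert-butyldimethylsilyloxy)methyl]dihydrofuran-2(3H)-one (4,5-trans)
Conditions: (Bu4N)4[W10O32] (2 mol%), MeCN, 390 nm LED, 20 °C, 3 (1.5 equiv) added over 6 h
Reagents that add atoms: none
Why: Proposed new method: photoexcited decatungstate abstracts the hydridic formyl hydrogen of 3, the alkynoyl σ-radical (no easy decarbonylation path) adds to the butenolide β-carbon C7 on the face anti to the C6 CH2OTBS group, and the α-lactone radical takes the hydrogen back from reduced decatungstate, so the C7–C8 bond and the C7 stereocentre (trans to C6) are set in one light-driven step; the closest known chemistry is the decatungstate-photocatalysed hydroacylation of electron-poor alkenes (radical Giese addition) with saturated and aromatic aldehydes and the trans-selective sensitised photoadditions to 5-substituted furan-2(5H)-ones, whereas a conjugated ynal has not been used as the acyl donor.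

Step 3
Reactants: 4 (4S,5S)-4-(but-2-ynoyl)-5-[(tert-butyldimethylsilyloxy)methyl]dihydrofuran-2(3H)-one
Product: 5 (4R,5S)-5-[(tert-butyldimethylsilyloxy)methyl]-4-[(1S)-1-hydroxybut-2-yn-1-yl]dihydrofuran-2(3H)-one
Conditions: LiBH(s-Bu)3, THF, −78 °C; AcOH, −78 °C
Reagents that add atoms: none
Why: Felkin–Anh 1,2-reduction of the ynone: the bulky borohydride approaches anti to the oxygen-bearing C6 ring branch, next to the small alkynyl group, and sets C8 under control of C7; the cold acid quench prevents lactone migration to the new alkoxide.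

Step 4
Reactants: 5 (4R,5S)-5-[(tert-butyldimethylsilyloxy)methyl]-4-[(1S)-1-hydroxybut-2-yn-1-yl]dihydrofuran-2(3H)-one
Product: 6 (4R,5S)-5-[(tert-butyldimethylsilyloxy)methyl]-4-[(1S,2E)-1-hydroxy-3-(triethylsilyl)but-2-en-1-yl]dihydrofuran-2(3H)-one
Conditions: Et3SiH, PtCl2 (5 mol%), XPhos (10 mol%), THF, 50 °C
Reagents that add atoms: triethylsilane, CC[SiH](CC)CC
Why: Platinum-catalysed syn hydrosilylation of a propargylic alcohol places silicon on the alkyne carbon remote from the carbinol and gives the E vinylsilane, which fixes the C9=C10 geometry and masks the later C10 iodide.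

Step 5
Reactants: 6 (4R,5S)-5-[(tert-butyldimethylsilyloxy)methyl]-4-[(1S,2E)-1-hydroxy-3-(triethylsilyl)but-2-en-1-yl]dihydrofuran-2(3H)-one
Product: 7 (1S,2E)-1-[(2S,3R)-2-[(tert-butyldimethylsilyloxy)methyl]-5-oxotetrahydrofuran-3-yl]-3-(triethylsilyl)but-2-en-1-yl (Z)-2-methylbut-2-enoate
Conditions: angelic acid, 2,4,6-Cl3C6H2COCl, Et3N, toluene, rt; then 6, 80 °C
Reagents that add atoms: angelic acid, C/C=C(/C)C(=O)O
Why: Yamaguchi esterification through the mixed anhydride acylates the hindered allylic alcohol with retention at C8 and avoids the angelate-to-tiglate isomerisation that nucleophilic amine catalysts cause.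

Step 6
Reactants: 7 (1S,2E)-1-[(2S,3R)-2-[(tert-butyldimethylsilyloxy)methyl]-5-oxotetrahydrofuran-3-yl]-3-(triethylsilyl)but-2-en-1-yl (Z)-2-methylbut-2-enoate
Product: 11 (1S,2E)-1-[(2S,3R)-2-[(tert-butyldimethylsilyloxy)methyl]-4-methylidene-5-oxotetrahydrofuran-3-yl]-3-(triethylsilyl)but-2-en-1-yl (Z)-2-methylbut-2-enoate, via lithium enolate 8 (not isolated), via Mannich base 9 (not isolated), via trimethylammonium iodide 10 (not isolated)
Conditions: LiN(SiMe3)2, THF, −78 °C; CH2=NMe2+ I−, −78 to 0 °C; MeI, MeOH, rt; NaHCO3, CH2Cl2–H2O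
Reagents that add atoms: dimethylmethylideneammonium iodide (Eschenmoser's salt), C=[N+](C)C.[I-]
Why: Eschenmoser methylenation: Mannich reaction of the lactone enolate (the angelate has no α-hydrogen), quaternisation and E1cB elimination give the exocyclic C11=C13 alkene; no stereocentre is touched.

Step 7
Reactants: 11 (1S,2E)-1-[(2S,3R)-2-[(tert-butyldimethylsilyloxy)methyl]-4-methylidene-5-oxotetrahydrofuran-3-yl]-3-(triethylsilyl)but-2-en-1-yl (Z)-2-methylbut-2-enoate
Product: 12 (1S,2E)-1-[(2S,3R)-2-(hydroxymethyl)-4-methylidene-5-oxotetrahydrofuran-3-yl]-3-(triethylsilyl)but-2-en-1-yl (Z)-2-methylbut-2-enoate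
Conditions: HF·pyridine, pyridine, THF, 0 °C
Reagents that add atoms: none
Why: Fluoride cleavage of the primary silyl ether; the vinyl C–Si bond, both esters and the α-methylene lactone are inert to buffered HF·pyridine.

Step 8
Reactants: 12 (1S,2E)-1-[(2S,3R)-2-(hydroxymethyl)-4-methylidene-5-oxotetrahydrofuran-3-yl]-3-(triethylsilyl)but-2-en-1-yl (Z)-2-methylbut-2-enoate
Product: 13 (1S,2E)-1-[(2S,3R)-2-formyl-4-methylidene-5-oxotetrahydrofuran-3-yl]-3-(triethylsilyl)but-2-en-1-yl (Z)-2-methylbut-2-enoate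
Conditions: Dess–Martin periodinane, CH2Cl2, 0 °C to rt
Reagents that add atoms: none
Why: Dess–Martin oxidation under near-neutral conditions gives the α-acyloxy aldehyde without epimerising C6; it is used at once.

Step 9
Reactants: 14 2-deoxy-D-ribose
Product: 15 methyl 2-deoxy-β-D-erythro-pentopyranoside
Conditions: MeOH, HCl (1 mol%), 20 °C, 18 h; crystallise
Reagents that add atoms: methanol, CO
Why: Fischer glycosidation under thermodynamic control gives the pyranoside, whose β anomer crystallises; the sugar C3 (the future C3 of the target) is not touched.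

Step 10
Reactants: 15 methyl 2-deoxy-β-D-erythro-pentopyranoside
Product: 16 methyl 3-O-acetyl-2-deoxy-β-D-erythro-pentopyranoside
Conditions: AcCl (1.05 equiv), Me2SnCl2 (5 mol%), i-Pr2NEt, THF, 0 °C
Reagents that add atoms: acetyl chloride, CC(=O)Cl
Why: Organotin-catalysed regioselective acylation of a cis-diol at its equatorial oxygen (O3 in the 1C4 chair, where OMe and O4 are axial) puts the target's acetate on the bought stereocentre.

Step 11
Reactants: 16 methyl 3-O-acetyl-2-deoxy-β-D-erythro-pentopyranoside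
Product: 17 (2R,4S)-2-methoxy-3,4-dihydro-2H-pyran-4-yl acetate
Conditions: Burgess reagent (MeO2CN−SO2N+Et3), toluene, 80 °C
Reagents that add atoms: none
Why: Burgess dehydration is a syn (Ei) elimination of the sulfamate; the only β-hydrogen cis to O4 is on the sugar C5 because H3 is trans to O4, so the 4,5-enol ether forms regiospecifically and C3 stays intact.

Step 12
Reactants: 17 (2R,4S)-2-methoxy-3,4-dihydro-2H-pyran-4-yl acetate
Product: 18 (2R,4S)-5-iodo-2-methoxy-3,4-dihydro-2H-pyran-4-yl acetate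
Conditions: NIS, AgNO3 (0.2 equiv), MeCN, 70 °C
Reagents that add atoms: N-iodosuccinimide, O=C1CCC(=O)N1I
Why: Electrophilic iodination of the enol ether at its nucleophilic β-carbon followed by proton loss (the known route from glycals to 2-iodoglycals) gives the vinyl iodide at the future C4.

Step 13
Reactants: 13 (1S,2E)-1-[(2S,3R)-2-formyl-4-methylidene-5-oxotetrahydrofuran-3-yl]-3-(triethylsilyl)but-2-en-1-yl (Z)-2-methylbut-2-enoate; 18 (2R,4S)-5-iodo-2-methoxy-3,4-dihydro-2H-pyran-4-yl acetate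
Product: 19 coupling product in which the formyl group of 13 has become a CH(OH) group bearing the (2R,4S)-4-acetoxy-2-methoxy-3,4-dihydro-2H-pyran-5-yl unit (both C5 epimers)
Conditions: CrCl2 (4 equiv), NiCl2 (2 mol%), DMF, rt
Reagents that add atoms: none
Why: Nozaki–Hiyama–Kishi coupling: zerovalent nickel inserts into the C–I bond and transmetalation to trivalent chromium gives a vinylchromium that adds only to the aldehyde (vinylsilane, esters and enoate are inert); the C5 carbinol forms as an epimer mixture that does not matter because C5 becomes sp2 in step 14.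

Step 14
Reactants: 19 coupling product (both C5 epimers)
Product: 20 (1S,2E)-1-[(2R,3S)-2-[(1E,3S)-3-acetoxy-2-formyl-5-oxopent-1-en-1-yl]-4-methylidene-5-oxotetrahydrofuran-3-yl]-3-(triethylsilyl)but-2-en-1-yl (Z)-2-methylbut-2-enoate
Conditions: PPTS (0.2 equiv), THF–H2O (10:1), rt
Reagents that add atoms: water, O
Why: Acid hydrolysis of a 3-alkoxy allylic alcohol (Stork–Danheiser-type 1,3-transposition): loss of the C5 hydroxyl through the oxocarbenium-stabilised allyl cation and addition of water at C15 open the pyran to the C15 enal and the C1 aldehyde, and the enal settles in the more stable geometry with C6 trans to the formyl group, which is the 4,5 geometry of the target.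

Step 15
Reactants: 20 (1S,2E)-1-[(2R,3S)-2-[(1E,3S)-3-acetoxy-2-formyl-5-oxopent-1-en-1-yl]-4-methylidene-5-oxotetrahydrofuran-3-yl]-3-(triethylsilyl)but-2-en-1-yl (Z)-2-methylbut-2-enoate
Product: 21 (1S,2E)-1-[(2R,3S)-2-[(1E,3S)-3-acetoxy-2-formyl-5-oxopent-1-en-1-yl]-4-methylidene-5-oxotetrahydrofuran-3-yl]-3-iodobut-2-en-1-yl (Z)-2-methylbut-2-enoate
Conditions: NIS, (CF3)2CHOH, 0 °C
Reagents that add atoms: N-iodosuccinimide, O=C1CCC(=O)N1I
Why: Iododesilylation (ipso substitution of the electron-rich vinylsilane) with retention of the E geometry unmasks the C10 iodide only after the first chromium coupling, so the two couplings cannot interfere.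

Step 16
Reactants: 21 (1S,2E)-1-[(2R,3S)-2-[(1E,3S)-3-acetoxy-2-formyl-5-oxopent-1-en-1-yl]-4-methylidene-5-oxotetrahydrofuran-3-yl]-3-iodobut-2-en-1-yl (Z)-2-methylbut-2-enoate
Product: 23 macrocyclic hydroxy enal (the target with C15 as CHO), via trimethylsilyl ether 22 (not isolated)
Conditions: CrCl2 (20 mol%), NiCl2·glyme (3 mol%), 4,4'-di-tert-butyl-2,2'-bipyridine (3 mol%), Me3SiCl (2.5 equiv), LiCl, DMF–THF, undivided cell, Al anode, Ni-foam cathode, 3 mA, 2.3 F/mol, 21 added over 10 h (final 2 mM), rt; then aq. citric acid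
Reagents that add atoms: none
Why: Proposed new method: cathodic reduction keeps a small amount of divalent chromium in turnover (aluminium anode as electron source), zerovalent nickel inserts into the C10–I bond, transmetalation gives the vinylchromium, which adds intramolecularly to the more electrophilic saturated C1 aldehyde (the enal would have to close an eight-membered ring holding an E alkene), and Me3SiCl frees chromium from the alkoxide; C1 is set 1,3-anti to the C3 acetoxy group through the chelate between the aldehyde and acetate oxygens in the ring-closing transition state; the closest known chemistry is the stoichiometric Nozaki–Hiyama–Kishi macrocyclisation and the chromium-electrocatalytic intermolecular coupling, which has not been used to close a ten-membered carbocycle.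

Step 17
Reactants: 23 macrocyclic hydroxy enal
Product: 24 (1S,3S,6R,7R,8R)-3-acetoxy-8-[(Z)-2-methylbut-2-enoyloxy]-1,15-dihydroxygermacra-4(5)Z,9(10)E,11(13)-trien-6,12-olide (CNP0153210.6)
Conditions: NaBH4, CeCl3·7H2O, MeOH, −78 °C
Reagents that add atoms: none
Why: Luche reduction: cerium-activated 1,2-reduction of the enal at −78 °C is faster than conjugate reduction of the α-methylene lactone and leaves the esters alone; no stereocentre is formed.

## Compound list

1 | (S)-5-(hydroxymethyl)furan-2(5H)-one | O=C1C=C[C@@H](CO)O1 | starting material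
2 | (S)-5-[(tert-butyldimethylsilyloxy)methyl]furan-2(5H)-one | O=C1C=C[C@@H](CO[Si](C)(C)C(C)(C)C)O1 | intermediate
3 | but-2-ynal | CC#CC=O | starting material
4 | (4S,5S)-4-(but-2-ynoyl)-5-[(tert-butyldimethylsilyloxy)methyl]dihydrofuran-2(3H)-one | O=C1C[C@H](C(=O)C#CC)[C@@H](CO[Si](C)(C)C(C)(C)C)O1 | intermediate
5 | (4R,5S)-5-[(tert-butyldimethylsilyloxy)methyl]-4-[(1S)-1-hydroxybut-2-yn-1-yl]dihydrofuran-2(3H)-one | O=C1C[C@H]([C@H](O)C#CC)[C@@H](CO[Si](C)(C)C(C)(C)C)O1 | intermediate
6 | (4R,5S)-5-[(tert-butyldimethylsilyloxy)methyl]-4-[(1S,2E)-1-hydroxy-3-(triethylsilyl)but-2-en-1-yl]dihydrofuran-2(3H)-one | O=C1C[C@H]([C@H](O)/C=C(/[Si](CC)(CC)CC)C)[C@@H](CO[Si](C)(C)C(C)(C)C)O1 | intermediate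
7 | (1S,2E)-1-[(2S,3R)-2-[(tert-butyldimethylsilyloxy)methyl]-5-oxotetrahydrofuran-3-yl]-3-(triethylsilyl)but-2-en-1-yl (Z)-2-methylbut-2-enoate | O=C1C[C@H]([C@H](OC(=O)/C(C)=C\C)/C=C(/[Si](CC)(CC)CC)C)[C@@H](CO[Si](C)(C)C(C)(C)C)O1 | intermediate
8 | lithium enolate of 7 | [Li+].[O-]C1=C[C@H]([C@H](OC(=O)/C(C)=C\C)/C=C(/[Si](CC)(CC)CC)C)[C@@H](CO[Si](C)(C)C(C)(C)C)O1 | intermediate
9 | Mannich base: 7 with a CH2NMe2 group on the lactone α-carbon (C11 epimers) | CN(C)CC1C(=O)O[C@H](CO[Si](C)(C)C(C)(C)C)[C@H]1[C@H](OC(=O)/C(C)=C\C)/C=C(/[Si](CC)(CC)CC)C | intermediate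
10 | trimethylammonium iodide of 9 | C[N+](C)(C)CC1C(=O)O[C@H](CO[Si](C)(C)C(C)(C)C)[C@H]1[C@H](OC(=O)/C(C)=C\C)/C=C(/[Si](CC)(CC)CC)C.[I-] | intermediate
11 | (1S,2E)-1-[(2S,3R)-2-[(tert-butyldimethylsilyloxy)methyl]-4-methylidene-5-oxotetrahydrofuran-3-yl]-3-(triethylsilyl)but-2-en-1-yl (Z)-2-methylbut-2-enoate | C=C1C(=O)O[C@H](CO[Si](C)(C)C(C)(C)C)[C@H]1[C@H](OC(=O)/C(C)=C\C)/C=C(/[Si](CC)(CC)CC)C | intermediate
12 | (1S,2E)-1-[(2S,3R)-2-(hydroxymethyl)-4-methylidene-5-oxotetrahydrofuran-3-yl]-3-(triethylsilyl)but-2-en-1-yl (Z)-2-methylbut-2-enoate | C=C1C(=O)O[C@H](CO)[C@H]1[C@H](OC(=O)/C(C)=C\C)/C=C(/[Si](CC)(CC)CC)C | intermediate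
13 | (1S,2E)-1-[(2S,3R)-2-formyl-4-methylidene-5-oxotetrahydrofuran-3-yl]-3-(triethylsilyl)but-2-en-1-yl (Z)-2-methylbut-2-enoate | C=C1C(=O)O[C@H](C=O)[C@H]1[C@H](OC(=O)/C(C)=C\C)/C=C(/[Si](CC)(CC)CC)C | intermediate
14 | 2-deoxy-D-ribose (2-deoxy-D-erythro-pentose, drawn open-chain) | O=CC[C@H](O)[C@H](O)CO | starting material
15 | methyl 2-deoxy-β-D-erythro-pentopyranoside | CO[C@H]1C[C@H](O)[C@H](O)CO1 | intermediate
16 | methyl 3-O-acetyl-2-deoxy-β-D-erythro-pentopyranoside | CO[C@H]1C[C@H](OC(C)=O)[C@H](O)CO1 | intermediate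
17 | (2R,4S)-2-methoxy-3,4-dihydro-2H-pyran-4-yl acetate | CO[C@H]1C[C@H](OC(C)=O)C=CO1 | intermediate
18 | (2R,4S)-5-iodo-2-methoxy-3,4-dihydro-2H-pyran-4-yl acetate | CO[C@H]1C[C@H](OC(C)=O)C(I)=CO1 | intermediate
19 | coupling product: 13 with CHO replaced by CH(OH) bearing the (2R,4S)-4-acetoxy-2-methoxy-3,4-dihydro-2H-pyran-5-yl group (both C5 epimers) | C=C1C(=O)O[C@H](C(O)C2=CO[C@@H](OC)C[C@@H]2OC(C)=O)[C@H]1[C@H](OC(=O)/C(C)=C\C)/C=C(/[Si](CC)(CC)CC)C | intermediate
20 | (1S,2E)-1-[(2R,3S)-2-[(1E,3S)-3-acetoxy-2-formyl-5-oxopent-1-en-1-yl]-4-methylidene-5-oxotetrahydrofuran-3-yl]-3-(triethylsilyl)but-2-en-1-yl (Z)-2-methylbut-2-enoate | C=C1C(=O)O[C@H](/C=C(/C=O)[C@@H](OC(C)=O)CC=O)[C@H]1[C@H](OC(=O)/C(C)=C\C)/C=C(/[Si](CC)(CC)CC)C | intermediate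
21 | (1S,2E)-1-[(2R,3S)-2-[(1E,3S)-3-acetoxy-2-formyl-5-oxopent-1-en-1-yl]-4-methylidene-5-oxotetrahydrofuran-3-yl]-3-iodobut-2-en-1-yl (Z)-2-methylbut-2-enoate | C=C1C(=O)O[C@H](/C=C(/C=O)[C@@H](OC(C)=O)CC=O)[C@H]1[C@H](OC(=O)/C(C)=C\C)/C=C(/I)C | intermediate
22 | 1-O-trimethylsilyl ether of 23 | C=C1C(=O)O[C@@H]2/C=C(/C=O)[C@@H](OC(C)=O)C[C@H](O[Si](C)(C)C)/C(C)=C/[C@@H](OC(=O)/C(C)=C\C)[C@@H]12 | intermediate
23 | (1S,3S,6R,7R,8R)-3-acetoxy-1-hydroxy-8-[(Z)-2-methylbut-2-enoyloxy]-15-oxogermacra-4(5),9(10)E,11(13)-trien-6,12-olide (4,5 geometry as in the target) | C=C1C(=O)O[C@@H]2/C=C(/C=O)[C@@H](OC(C)=O)C[C@H](O)/C(C)=C/[C@@H](OC(=O)/C(C)=C\C)[C@@H]12 | intermediate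
24 | (1S,3S,6R,7R,8R)-3-acetoxy-8-[(Z)-2-methylbut-2-enoyloxy]-1,15-dihydroxygermacra-4(5)Z,9(10)E,11(13)-trien-6,12-olide (CNP0153210.6) | C=C1C(=O)O[C@@H]2/C=C(/CO)[C@@H](OC(C)=O)C[C@H](O)/C(C)=C/[C@@H](OC(=O)/C(C)=C\C)[C@@H]12 | target

## Step count and risks

Total steps: 17. Longest linear sequence: 13 (steps 1–8 and 13–17, from 1).

The three steps most likely to fail:

Step 2 (new photochemical acylation; the ynal may oligomerise or the acyl radical may add poorly). The fallback uses known chemistry, sets out from 2 and comes back at 4. Benzophenone-sensitised photoaddition of 1,3-dioxolane to 2 (350 nm, dioxolane as solvent) gives the trans dioxolanyl lactone F1. PPTS in wet acetone frees the aldehyde F2. CH3C≡CMgBr in THF at −78 °C adds to give the propargylic alcohols F3 as both carbinol epimers, and Dess–Martin oxidation of F3 returns the ynone 4.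

Step 3 (C8 diastereoselectivity rests on the C6 branch acting as the large group). The fallback sets out from 4 and comes back at 7, replacing steps 3–5. If hydride delivery gives mainly the other carbinol epimer (for example with Zn(BH4)2), that propargylic alcohol F4 is hydrosilylated as in step 4 to the vinylsilane alcohol F5. F5 is then esterified with angelic acid under Mitsunobu conditions (PPh3, diisopropyl azodicarboxylate, toluene, 0 °C), which inverts C8 and gives 7 directly; attack at the fully substituted silyl-bearing alkene carbon is blocked.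

Step 16 (new electrochemical ring closure; risks are oligomerisation, reduction of the enal and the wrong C1 epimer). The fallback uses known chemistry, sets out from 21 and comes back at 23. It is the classical stoichiometric Nozaki–Hiyama–Kishi macrocyclisation (CrCl2 10 equiv, NiCl2 1 mol%, DMSO–THF, 21 added by syringe pump to 1 mM), with no current and no silyl chloride, so the chromium alkoxide of 23 is hydrolysed on work-up and no new compound is made.

## Further compounds

F1 | step 2 | (4S,5S)-5-[(tert-butyldimethylsilyloxy)methyl]-4-(1,3-dioxolan-2-yl)dihydrofuran-2(3H)-one | O=C1C[C@H](C2OCCO2)[C@@H](CO[Si](C)(C)C(C)(C)C)O1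
F2 | step 2 | (2S,3S)-2-[(tert-butyldimethylsilyloxy)methyl]-5-oxotetrahydrofuran-3-carbaldehyde | O=C1C[C@H](C=O)[C@@H](CO[Si](C)(C)C(C)(C)C)O1
F3 | step 2 | (4R,5S)-5-[(tert-butyldimethylsilyloxy)methyl]-4-(1-hydroxybut-2-yn-1-yl)dihydrofuran-2(3H)-one (both carbinol epimers) | O=C1C[C@H](C(O)C#CC)[C@@H](CO[Si](C)(C)C(C)(C)C)O1
F4 | step 3 | (4R,5S)-5-[(tert-butyldimethylsilyloxy)methyl]-4-[(1R)-1-hydroxybut-2-yn-1-yl]dihydrofuran-2(3H)-one | O=C1C[C@H]([C@@H](O)C#CC)[C@@H](CO[Si](C)(C)C(C)(C)C)O1
F5 | step 3 | (4R,5S)-5-[(tert-butyldimethylsilyloxy)methyl]-4-[(1R,2E)-1-hydroxy-3-(triethylsilyl)but-2-en-1-yl]dihydrofuran-2(3H)-one | O=C1C[C@H]([C@@H](O)/C=C(/[Si](CC)(CC)CC)C)[C@@H](CO[Si](C)(C)C(C)(C)C)O1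
F0 | step 16 | none | none
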